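**Retrosynthetic overview**
1. Ring B (ten-membered, C1–C10) is opened at C6=C7 (intramolecular vinylogous aldol/elimination of a butenolide with a free C7H2 onto a C6 aldehyde) and at C8–C9 (Negishi coupling of a C9 alkylzinc with a tetronic acid triflate).
2. Ring A (C1, C10, C11, C12, C13, C14) is a cyclohex-3-enol. The unit O14–C14–C13–C12=C11 is the adduct of a C11–C13 allyl anion and a C14 aldehyde, and this homoallylic O14/C11=C12 relationship makes the key step possible.
3. Moving O14 back onto C11 turns ring A into the five-membered oxacycle O–C14–C1–C10–C11 (a 2-methoxy-5-methyl-5-vinyltetrahydrofuran). Reductive cleavage of its allylic C11–O bond and reclosure from C13 to C14 swaps O for C12–C13 (five to six ring atoms) and sets C14.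
4. The oxacycle comes from a γ-lactone. C1 and C2 are set by a lactone-enolate aldol with a C2–C6 aldehyde made from (R)-2-methylglycidol (C5), C10 by CBS reduction/Johnson–Claisen chirality transfer, and the ring is closed by iodolactonisation.
5. Order of ring formation: γ-lactone/tetrahydrofuran ring, then ring A by ring expansion, then the preformed butenolide is attached, then ring B.

Key step: step 13

Remark: briarane numbering of the target is used for every intermediate (C1 quaternary carbon with Me-15, C2 isovalerate carbon, C5 tertiary carbinol with Me-16, C6=C7, C8=C17 with Me-18, C19 lactone carbonyl, C9 CH2, C10 CH, C11 with Me-20, C12, C13 CH2, C14 acetate carbon); centres that are erased later (C1 before step 9; C11, C12 and C14 before step 13) are carried as epimer mixtures and left undefined in the SMILES.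

Step 1
Reactants: 1 (R)-2-methylglycidol; 2 allylmagnesium chloride
Product: 3 (S)-2-methylhex-5-ene-1,2-diol
Conditions: 2 (2.5 equiv), CuI (10 mol %), THF, −30 to 0 °C; aq NH4Cl
Reagents that add atoms: none
Why: Copper-catalysed SN2 opening of the 2,2-disubstituted epoxide at its CH2 terminus leaves the chiral-pool stereocentre (C5) untouched and delivers C2–C6 with Me-16.

Step 2
Reactants: 3 (S)-2-methylhex-5-ene-1,2-diol
Product: 4 (S)-4-(but-3-en-1-yl)-2,2,4-trimethyl-1,3-dioxolane
Conditions: Me2C(OMe)2, PPTS (cat.), CH2Cl2, rt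
Reagents that add atoms: 2,2-dimethoxypropane COC(C)(C)OC
Why: Acid-catalysed transketalisation gives the five-membered acetonide, which masks O5 and O6 through all basic and reductive steps.

Step 3
Reactants: 4 (S)-4-(but-3-en-1-yl)-2,2,4-trimethyl-1,3-dioxolane
Product: 5 3-[(S)-2,2,4-trimethyl-1,3-dioxolan-4-yl]propanal
Conditions: O3, CH2Cl2, −78 °C; Me2S, −78 °C to rt
Reagents that add atoms: ozone [O-][O+]=O
Why: Ozonolysis with reductive work-up cleaves the only alkene to the C2 aldehyde.

Step 4
Reactants: 6 (tert-butyldimethylsilyloxy)acetaldehyde; 7 3-(triphenylphosphoranylidene)butan-2-one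
Product: 8 (E)-5-(tert-butyldimethylsilyloxy)-3-methylpent-3-en-2-one
Conditions: toluene, 80 °C
Reagents that add atoms: none
Why: Wittig olefination with the stabilised α-branched ylide should give the (E)-trisubstituted enone that holds C9–C13 and Me-20.

Step 5
Reactants: 8 (E)-5-(tert-butyldimethylsilyloxy)-3-methylpent-3-en-2-one
Product: 9 (R,E)-5-(tert-butyldimethylsilyloxy)-3-methylpent-3-en-2-ol
Conditions: (S)-2-methyl-CBS-oxazaborolidine (10 mol %), BH3·SMe2, THF, −30 °C; MeOH
Reagents that add atoms: none
Why: Corey–Bakshi–Shibata reduction, with the alkenyl group as the large and methyl as the small substituent, sets the (R)-carbinol at C12 that relays chirality to C10.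

Step 6
Reactants: 9 (R,E)-5-(tert-butyldimethylsilyloxy)-3-methylpent-3-en-2-ol; 10 triethyl orthopropionate
Product: 12 ethyl (3R,4E)-3-[(tert-butyldimethylsilyloxy)methyl]-2,4-dimethylhex-4-enoate, via ketene acetal 11 (not isolated)
Conditions: EtCO2H (cat.), xylenes, 140 °C, EtOH distilled off
Reagents that add atoms: none
Why: Johnson–Claisen rearrangement through a chair with the C13 methyl equatorial forms C1–C10 suprafacially, so the C12 configuration is transferred to C10 (C1 stays an epimer mixture that is erased in step 9).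

Step 7
Reactants: 12 ethyl (3R,4E)-3-[(tert-butyldimethylsilyloxy)methyl]-2,4-dimethylhex-4-enoate
Product: 13 iodolactone 4-[(tert-butyldimethylsilyloxy)methyl]-5-(1-iodoethyl)-3,5-dimethyldihydrofuran-2(3H)-one
Conditions: I2, MeCN, 0 °C to rt, dark; aq Na2S2O3
Reagents that add atoms: iodine II
Why: Iodolactonisation, in which the ester carbonyl opens the iodonium ion 5-exo at the tertiary C11 and iodide dealkylates the oxocarbenium ion, closes the ring O–C14–C1–C10–C11 (the C11 configuration is irrelevant because C11 becomes sp2 in step 13).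

Step 8
Reactants: 13 iodolactone
Product: 14 vinyl lactone 4-[(tert-butyldimethylsilyloxy)methyl]-3,5-dimethyl-5-vinyldihydrofuran-2(3H)-one
Conditions: DBU, toluene, 80 °C
Reagents that add atoms: none
Why: E2 dehydroiodination can only take a C13 hydrogen because C11 is fully substituted, and so gives the C12=C13 vinyl group.

Step 9
Reactants: 14 vinyl lactone; 5 3-[(S)-2,2,4-trimethyl-1,3-dioxolan-4-yl]propanal
Product: 16 aldol adduct (C1 quaternary lactone with free C2 hydroxyl), via lithium enolate 15 (not isolated)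
Conditions: LiN(i-Pr)2, THF, −78 °C; then 5, −78 °C; AcOH in THF, −78 °C
Reagents that add atoms: none
Why: In this aldol addition of the ring-locked lithium enolate the aldehyde approaches the face opposite the C10 CH2OTBS group (sets quaternary C1), and a Zimmerman–Traxler chair with the aldehyde chain equatorial places O2 anti to C10 and syn to Me-15 (sets C2).

Step 10
Reactants: 16 aldol adduct
Product: 17 C2 tert-butyldimethylsilyl ether of the lactone
Conditions: TBSOTf, 2,6-lutidine, CH2Cl2, 0 °C
Reagents that add atoms: tert-butyldimethylsilyl triflate CC(C)(C)[Si](C)(C)OS(=O)(=O)C(F)(F)F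
Why: Silylation with the reactive triflate protects the hindered C2 carbinol and blocks retro-aldol cleavage.

Step 11
Reactants: 17 C2 silyl ether lactone
Product: 18 lactol (C14 hemiacetal)
Conditions: i-Bu2AlH, CH2Cl2, −78 °C; aq potassium sodium tartrate
Reagents that add atoms: none
Why: Half-reduction of the γ-lactone stops at the lactol because the aluminium hemiacetal is stable at −78 °C.

Step 12
Reactants: 18 lactol
Product: 19 methyl acetal (2-methoxy-5-methyl-5-vinyltetrahydrofuran)
Conditions: MeI, Ag2O, 4 Å MS, CH2Cl2, rt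
Reagents that add atoms: iodomethane CI
Why: Silver oxide mediated O-methylation (Purdie methylation) fixes the lactol as the mixed acetal without a free alkoxide, so no silyl shift or ring opening occurs, and gives C14 a leaving group for step 13.

Step 13
Reactants: 19 methyl acetal
Product: 23 ring A acetate (14S cyclohex-3-enyl acetate), via dilithio hemiacetal 20 (not isolated), via allyllithium aldehyde 21 (not isolated), via lithium alkoxide 22 (not isolated)
Conditions: lithium 4,4'-di-tert-butylbiphenylide (LiDBB, 2.1 equiv), THF, −78 °C, then −78 to −30 °C; Ac2O, −30 to 0 °C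
Reagents that add atoms: acetic anhydride CC(=O)OC(C)=O
Why: Proposed new method: two single-electron transfers from LiDBB to 19 should cleave the weakest bond, the tertiary allylic C11–O bond of the five-membered ring (O, C14, C1, C10, C11), to give the C11–C13 allyllithium and the lithium hemiacetal alkoxide 20, which expels methoxide and so unmasks the C14 aldehyde 21 next to its own nucleophile. The allyllithium then adds through its unsubstituted terminus C13 to C14 (6-exo-trig), so that O is replaced in the ring by C12–C13 and the oxacycle grows by one atom into ring A, with the C11=C12 double bond fixed in position and, by the ring, in geometry. The closest known reaction types are the reductive lithiation of allylic and cyclic benzylic ethers with lithium arenides, the ring expansion of 2-lithio-6-vinyltetrahydropyrans by [2,3]-Wittig rearrangement, and the alkoxide-accelerated 2-vinylcyclobutanol to cyclohex-3-enol rearrangement, which runs through the same allyl anion/aldehyde pair. C14 is the only new stereocentre: in the chair-like closure C2 and C9 stay equatorial, Me-15 is axial, and the aldehyde H rather than O takes the crowded slot between Me-15 and C2 (Felkin–Anh, C2 branch anti to the incoming C13), which puts O14 axial and anti to Me-15 as in the target, while C1, C2, C5 and C10 are untouched and both C11 epimers converge. The step needs C11–O cleavage in preference to acetal C–O or Si–O cleavage (secured by the tertiary allylic activation at −78 °C), attack through C13 and not C11 (the alternative is a strained cyclobutanol flanked by two quaternary carbons that can revert), and capture of alkoxide 22 by Ac2O before the C2 silyl group can migrate.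

Step 14
Reactants: 23 ring A acetate
Product: 24 C2,C9-diol
Conditions: HF·pyridine, pyridine, THF, 0 °C to rt
Reagents that add atoms: none
Why: Fluoride-mediated desilylation under acidic buffering frees O2 and O9 while the acetate stays on O14 (no alkoxide, hence no acyl shift) and the acetonide survives.

Step 15
Reactants: 24 C2,C9-diol
Product: 25 C9 iodide
Conditions: I2, PPh3, imidazole, CH2Cl2, 0 °C
Reagents that add atoms: iodine II
Why: Appel-type iodination is selective for the primary C9 alcohol over the neopentyl-like secondary C2 alcohol.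

Step 16
Reactants: 25 C9 iodide
Product: 26 C9 iodide C2 isovalerate
Conditions: (Me2CHCH2CO)2O, DMAP, Et3N, CH2Cl2, rt
Reagents that add atoms: isovaleric anhydride CC(C)CC(=O)OC(=O)CC(C)C
Why: DMAP-catalysed acylation installs the isovalerate on the only free hydroxyl (C2) with retention.

Step 17
Reactants: 27 3-methyltetronic acid
Product: 28 4-methyl-5-oxo-2,5-dihydrofuran-3-yl triflate
Conditions: Tf2O, i-Pr2NEt, CH2Cl2, −78 °C
Reagents that add atoms: triflic anhydride O=S(=O)(OS(=O)(=O)C(F)(F)F)C(F)(F)F
Why: O-Triflation of the tetronic acid enol gives a β-triflyloxybutenolide that undergoes oxidative addition readily.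

Step 18
Reactants: 26 C9 iodide C2 isovalerate; 28 butenolide triflate
Product: 30 ring A butenolide, via alkylzinc iodide 29 (not isolated)
Conditions: Zn dust, LiCl, THF, 40 °C; then 28, Pd(dppf)Cl2 (5 mol %), THF/DMA, rt to 45 °C
Reagents that add atoms: none
Why: In this Negishi coupling the direct zinc insertion tolerates both esters and the bidentate dppf ligand favours reductive elimination over β-hydride elimination, forming C8–C9 without touching C10.

Step 19
Reactants: 30 ring A butenolide
Product: 31 C5,C6-diol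
Conditions: AcOH/H2O 4:1, 40 °C
Reagents that add atoms: none
Why: Mild aqueous acid hydrolyses the acetonide and leaves the esters, the butenolide and the trisubstituted alkene intact.

Step 20
Reactants: 31 C5,C6-diol
Product: 32 C6 aldehyde with free C5 hydroxyl
Conditions: TEMPO (cat.), PhI(OAc)2, CH2Cl2, rt
Reagents that add atoms: none
Why: Oxoammonium (TEMPO) oxidation takes only the primary C6 alcohol, since the tertiary C5 carbinol cannot be oxidised and the aldehyde has no α-hydrogen to epimerise.

Step 21
Reactants: 32 C6 aldehyde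
Product: 35 macrocycle with C5 triethylsilyl ether, via silyloxyfuran aldehyde 33 (not isolated), via macrocyclic aldol silyl ether 34 (not isolated)
Conditions: TESOTf, i-Pr2NEt, CH2Cl2 (2 mM), −78 to 0 °C; then DBU, 0 °C to rt
Reagents that add atoms: triethylsilyl triflate CC[Si](CC)(CC)OS(=O)(=O)C(F)(F)F
Why: Intramolecular vinylogous Mukaiyama aldol addition of the in situ formed 2-silyloxyfuran through C7 (its other nucleophilic site C17 is blocked by Me-18) to the C6 aldehyde at high dilution closes ring B, and E1cB loss of silanolate with DBU gives C6=C7, whose (E) geometry (C5 cis to C8) is the in-ring cis arrangement that a ten-membered ring prefers.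

Step 22
Reactants: 35 macrocycle with C5 triethylsilyl ether
Product: 36 target CNP0208239.1
Conditions: HF·pyridine, THF, 0 °C
Reagents that add atoms: none
Why: Fluoride cleavage of the tertiary triethylsilyl ether under mildly acidic conditions frees O5 without touching the esters or the alkylidene butenolide.

**Compound list**
1 | (R)-2-methylglycidol | C1[C@](C)(O1)CO | starting material
2 | allylmagnesium chloride | C=CC[Mg]Cl | starting material
3 | (S)-2-methylhex-5-ene-1,2-diol | C=CCC[C@](C)(O)CO | intermediate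
4 | (S)-4-(but-3-en-1-yl)-2,2,4-trimethyl-1,3-dioxolane | C=CCC[C@@]1(C)COC(C)(C)O1 | intermediate
5 | 3-[(S)-2,2,4-trimethyl-1,3-dioxolan-4-yl]propanal | O=CCC[C@@]1(C)COC(C)(C)O1 | intermediate
6 | (tert-butyldimethylsilyloxy)acetaldehyde | O=CCO[Si](C)(C)C(C)(C)C | starting material
7 | 3-(triphenylphosphoranylidene)butan-2-one | CC(=O)C(C)=P(c1ccccc1)(c1ccccc1)c1ccccc1 | starting material
8 | (E)-5-(tert-butyldimethylsilyloxy)-3-methylpent-3-en-2-one | CC(=O)/C(C)=C/CO[Si](C)(C)C(C)(C)C | intermediate
9 | (R,E)-5-(tert-butyldimethylsilyloxy)-3-methylpent-3-en-2-ol | C[C@@H](O)/C(C)=C/CO[Si](C)(C)C(C)(C)C | intermediate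
10 | triethyl orthopropionate | CCC(OCC)(OCC)OCC | starting material
11 | mixed ketene acetal of 9 | CCOC(=CC)O[C@H](C)/C(C)=C/CO[Si](C)(C)C(C)(C)C | intermediate
12 | ethyl (3R,4E)-3-[(tert-butyldimethylsilyloxy)methyl]-2,4-dimethylhex-4-enoate (C1 epimers) | CCOC(=O)C(C)[C@@H](CO[Si](C)(C)C(C)(C)C)/C(C)=C/C | intermediate
13 | iodolactone (C1, C11, C12 epimers) | CC1C(=O)OC(C)(C(C)I)[C@@H]1CO[Si](C)(C)C(C)(C)C | intermediate
14 | vinyl lactone (C1, C11 epimers) | CC1C(=O)OC(C)(C=C)[C@@H]1CO[Si](C)(C)C(C)(C)C | intermediate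
15 | lithium enolate of 14 | CC1=C(O[Li])OC(C)(C=C)[C@@H]1CO[Si](C)(C)C(C)(C)C | intermediate
16 | aldol adduct (C1, C2, C5, C10 as in the target) | O=C1OC(C)(C=C)[C@H](CO[Si](C)(C)C(C)(C)C)[C@@]1(C)[C@@H](O)CC[C@@]2(C)COC(C)(C)O2 | intermediate
17 | C2 silyl ether lactone | O=C1OC(C)(C=C)[C@H](CO[Si](C)(C)C(C)(C)C)[C@@]1(C)[C@@H](O[Si](C)(C)C(C)(C)C)CC[C@@]2(C)COC(C)(C)O2 | intermediate
18 | lactol | OC1OC(C)(C=C)[C@H](CO[Si](C)(C)C(C)(C)C)[C@@]1(C)[C@@H](O[Si](C)(C)C(C)(C)C)CC[C@@]2(C)COC(C)(C)O2 | intermediate
19 | methyl acetal | COC1OC(C)(C=C)[C@H](CO[Si](C)(C)C(C)(C)C)[C@@]1(C)[C@@H](O[Si](C)(C)C(C)(C)C)CC[C@@]2(C)COC(C)(C)O2 | intermediate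
20 | dilithio hemiacetal (allyllithium, hemiacetal alkoxide) | [Li]CC=C(C)[C@H](CO[Si](C)(C)C(C)(C)C)[C@](C)(C(OC)O[Li])[C@@H](O[Si](C)(C)C(C)(C)C)CC[C@@]1(C)COC(C)(C)O1 | intermediate
21 | allyllithium aldehyde | [Li]CC=C(C)[C@H](CO[Si](C)(C)C(C)(C)C)[C@](C)(C=O)[C@@H](O[Si](C)(C)C(C)(C)C)CC[C@@]1(C)COC(C)(C)O1 | intermediate
22 | lithium alkoxide of ring A | [Li]O[C@H]1CC=C(C)[C@H](CO[Si](C)(C)C(C)(C)C)[C@@]1(C)[C@@H](O[Si](C)(C)C(C)(C)C)CC[C@@]2(C)COC(C)(C)O2 | intermediate
23 | ring A acetate | CC(=O)O[C@H]1CC=C(C)[C@H](CO[Si](C)(C)C(C)(C)C)[C@@]1(C)[C@@H](O[Si](C)(C)C(C)(C)C)CC[C@@]2(C)COC(C)(C)O2 | intermediate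
24 | C2,C9-diol | CC(=O)O[C@H]1CC=C(C)[C@H](CO)[C@@]1(C)[C@@H](O)CC[C@@]2(C)COC(C)(C)O2 | intermediate
25 | C9 iodide | CC(=O)O[C@H]1CC=C(C)[C@H](CI)[C@@]1(C)[C@@H](O)CC[C@@]2(C)COC(C)(C)O2 | intermediate
26 | C9 iodide C2 isovalerate | CC(=O)O[C@H]1CC=C(C)[C@H](CI)[C@@]1(C)[C@@H](OC(=O)CC(C)C)CC[C@@]2(C)COC(C)(C)O2 | intermediate
27 | 3-methyltetronic acid | CC1=C(O)COC1=O | starting material
28 | 4-methyl-5-oxo-2,5-dihydrofuran-3-yl triflate | CC1=C(OS(=O)(=O)C(F)(F)F)COC1=O | intermediate
29 | alkylzinc iodide | CC(=O)O[C@H]1CC=C(C)[C@H](C[Zn]I)[C@@]1(C)[C@@H](OC(=O)CC(C)C)CC[C@@]2(C)COC(C)(C)O2 | intermediate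
30 | ring A butenolide | CC(=O)O[C@H]1CC=C(C)[C@H](CC2=C(C)C(=O)OC2)[C@@]1(C)[C@@H](OC(=O)CC(C)C)CC[C@@]3(C)COC(C)(C)O3 | intermediate
31 | C5,C6-diol | CC(=O)O[C@H]1CC=C(C)[C@H](CC2=C(C)C(=O)OC2)[C@@]1(C)[C@@H](OC(=O)CC(C)C)CC[C@](C)(O)CO | intermediate
32 | C6 aldehyde | CC(=O)O[C@H]1CC=C(C)[C@H](CC2=C(C)C(=O)OC2)[C@@]1(C)[C@@H](OC(=O)CC(C)C)CC[C@](C)(O)C=O | intermediate
33 | silyloxyfuran aldehyde (C5 silyl ether) | CC(=O)O[C@H]1CC=C(C)[C@H](Cc2coc(O[Si](CC)(CC)CC)c2C)[C@@]1(C)[C@@H](OC(=O)CC(C)C)CC[C@](C)(O[Si](CC)(CC)CC)C=O | intermediate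
34 | macrocyclic aldol silyl ether (C6, C7 epimers) | CC(=O)O[C@H]1CC=C(C)[C@@H]2CC3=C(C)C(=O)OC3C(O[Si](CC)(CC)CC)[C@@](C)(O[Si](CC)(CC)CC)CC[C@H](OC(=O)CC(C)C)[C@@]12C | intermediate
35 | macrocycle with C5 triethylsilyl ether | CC(=O)O[C@H]1CC=C(C)[C@@H]2CC3=C(C)C(=O)O/C3=C/[C@@](C)(O[Si](CC)(CC)CC)CC[C@H](OC(=O)CC(C)C)[C@@]12C | intermediate
36 | CNP0208239.1 (1S,2S,5S,10S,14S; 6E) | CC(=O)O[C@H]1CC=C(C)[C@@H]2CC3=C(C)C(=O)O/C3=C/[C@@](C)(O)CC[C@H](OC(=O)CC(C)C)[C@@]12C | target

**Step count and risks**

Total step count: 22. Longest linear sequence: 18 (steps 4–16 and 18–22). Steps 1–3 join at step 9 and step 17 joins at step 18.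

Steps most likely to fail:

1. **Step 13** (bears the label).
   - What may go wrong: electron transfer may not discriminate between the allylic C–O bond and other sites, the allyllithium may be protonated before the aldehyde is unmasked, closure may be slow enough for the C2 silyl group to shift onto O14, or the facial preference at C14 may be weak.
   - Fallback: it uses known chemistry, sets out from lactol 18 and comes back at 23.
   - Lactol 18 is converted with PhSSPh and Bu3P into the 2-phenylthio tetrahydrofuran F1.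
   - Reductive lithiation of the C–S bond with LiDBB at −78 °C gives the 2-lithio ether F2.
   - F2 undergoes Wittig rearrangement with ring expansion, as its six-membered homologues do, to the ring A alcohol F3 as a C14 epimer mixture.
   - Dess–Martin oxidation gives the β,γ-unsaturated ketone F4.
   - Reduction with LiBH(s-Bu)3 from the equatorial side, as with other 2,2-disubstituted cyclohexanones, gives the axial 14S alcohol F5.
   - Acetylation (Ac2O, DMAP) returns to 23.

2. **Step 21.**
   - What may go wrong: transannular strain may slow the ten-membered closure so much that oligomerisation or silyl ketene acetal formation at the esters takes over.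
   - Fallback: it changes the ring-closing bond, sets out from 26 and comes back at 34.
   - The acetonide of 26 is hydrolysed (AcOH/H2O) to the iodo diol F6, and the primary alcohol is oxidised (TEMPO, PhI(OAc)2) to the iodo aldehyde F7.
   - Triflate 28 is converted with TESOTf and i-Pr2NEt into the silyloxyfuran triflate F8, which adds intermolecularly through C7 to F7. This forms C6–C7 first and gives the open-chain adduct F9, which carries both the alkyl iodide and the vinyl triflate.
   - Zinc insertion gives the alkylzinc iodide F10.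
   - Slow addition of F10 to Pd(dppf)Cl2 closes ring B at C8–C9 by intramolecular Negishi coupling, which delivers 34.
   - DBU then gives 35 as in step 21, so that the double-bond geometry is still set inside the ring.

3. **Step 9.**
   - What may go wrong: the hindered tetrasubstituted enolate may discriminate poorly between the aldehyde faces (C2), or retro-aldol equilibration may erode the selectivity.
   - Fallback: it sets C2 by ketone reduction instead of by the aldol transition state, sets out from 16 as a C2 epimer mixture and comes back at 16 as a single epimer.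
   - Dess–Martin oxidation gives the β-keto lactone F11.
   - Non-chelating reduction with LiBH(s-Bu)3 at −78 °C, in the conformer with the two carbonyl dipoles opposed and with hydride entering from the Me-15 side rather than the C10 side, should give the 2S alcohol.

**Further compounds**
F1 | step 13 | 2-phenylthio tetrahydrofuran | c1ccccc1SC1OC(C)(C=C)[C@H](CO[Si](C)(C)C(C)(C)C)[C@@]1(C)[C@@H](O[Si](C)(C)C(C)(C)C)CC[C@@]2(C)COC(C)(C)O2
F2 | step 13 | 2-lithio ether | [Li]C1OC(C)(C=C)[C@H](CO[Si](C)(C)C(C)(C)C)[C@@]1(C)[C@@H](O[Si](C)(C)C(C)(C)C)CC[C@@]2(C)COC(C)(C)O2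
F3 | step 13 | ring A alcohol (C14 epimers) | OC1CC=C(C)[C@H](CO[Si](C)(C)C(C)(C)C)[C@@]1(C)[C@@H](O[Si](C)(C)C(C)(C)C)CC[C@@]2(C)COC(C)(C)O2
F4 | step 13 | β,γ-unsaturated ketone | O=C1CC=C(C)[C@H](CO[Si](C)(C)C(C)(C)C)[C@@]1(C)[C@@H](O[Si](C)(C)C(C)(C)C)CC[C@@]2(C)COC(C)(C)O2
F5 | step 13 | 14S alcohol | O[C@H]1CC=C(C)[C@H](CO[Si](C)(C)C(C)(C)C)[C@@]1(C)[C@@H](O[Si](C)(C)C(C)(C)C)CC[C@@]2(C)COC(C)(C)O2
F6 | step 21 | iodo diol | CC(=O)O[C@H]1CC=C(C)[C@H](CI)[C@@]1(C)[C@@H](OC(=O)CC(C)C)CC[C@](C)(O)CO
F7 | step 21 | iodo aldehyde | CC(=O)O[C@H]1CC=C(C)[C@H](CI)[C@@]1(C)[C@@H](OC(=O)CC(C)C)CC[C@](C)(O)C=O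
F8 | step 21 | silyloxyfuran triflate | Cc1c(O[Si](CC)(CC)CC)occ1OS(=O)(=O)C(F)(F)F
F9 | step 21 | open-chain adduct | CC(=O)O[C@H]1CC=C(C)[C@H](CI)[C@@]1(C)[C@@H](OC(=O)CC(C)C)CC[C@](C)(O[Si](CC)(CC)CC)C(O[Si](CC)(CC)CC)C2OC(=O)C(C)=C2OS(=O)(=O)C(F)(F)F
F10 | step 21 | alkylzinc iodide | CC(=O)O[C@H]1CC=C(C)[C@H](C[Zn]I)[C@@]1(C)[C@@H](OC(=O)CC(C)C)CC[C@](C)(O[Si](CC)(CC)CC)C(O[Si](CC)(CC)CC)C2OC(=O)C(C)=C2OS(=O)(=O)C(F)(F)F
F11 | step 9 | β-keto lactone | O=C1OC(C)(C=C)[C@H](CO[Si](C)(C)C(C)(C)C)[C@@]1(C)C(=O)CC[C@@]2(C)COC(C)(C)O2
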